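**Retrosynthetic overview**

1. The target is numbered as 3,5-bis(angeloyloxy)-2,6,6,9-tetramethyltricyclo[5.4.0.0(2,8)]undecan-11-one. The cyclobutane is C1–C2–C8–C7, the six-membered ring is C1/C7–C11, and the seven-membered ring is C1–C7.
2. Angelates ⇐ anti-3,5-diol ⇐ enone (C3 by copper-catalysed borylation, C5 by hydroxyl-directed reduction); C11 ketone ⇐ exocyclic methylene.
3. Seven-membered ring ⇐ aldol condensation between a C3 aldehyde on quaternary C2 and a C5 methyl ketone on quaternary C6. The C7 side chain ⇐ cyclobutanone C7=O.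
4. Cyclobutane and six-membered ring ⇐ intramolecular vinylketene–alkene [2+2], forming C7–C8 and C1–C2. The enabling feature: C7 is the one cyclobutane CH with a single acyclic carbon substituent, flanked by the bridgehead CH carbons C1 and C8 of a bicyclo[3.1.1]heptane, while C2 is fully substituted. This is the imprint of a ketene carbonyl carbon (C7) and a trisubstituted alkene (C8=C2) joined by the C9–C11 tether.
5. Order of ring formation: four- and six-membered rings together (step 8), then the seven-membered ring (step 13).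

Key step: step 8

Remark: both acyl groups are read from the SMILES as (Z)-2-methylbut-2-enoyl (angeloyl). Target numbering is used for all intermediates; in the acyclic acids the carboxyl carbon is C7, followed by C1, C11 (its methyl becomes the methylidene carbon), C10, C9, C8, C2 and C3. Both enantiomers of 3-bromo-2-methylpropan-1-ol are taken as commercially available.

**Route**

Step 1
Reactants: 1 (S)-3-bromo-2-methylpropan-1-ol
Product: 2 (S)-(3-bromo-2-methylpropoxy)(tert-butyl)dimethylsilane
Conditions: TBSCl, imidazole, CH2Cl2, 0 °C → rt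
Reagents that add atoms: tert-butyl(chloro)dimethylsilane, CC(C)(C)[Si](C)(C)Cl
Why: Silyl ether formation masks the hydroxyl for the organometallic step; the C9 stereocentre is not involved.

Step 2
Reactants: 2 (S)-(3-bromo-2-methylpropoxy)(tert-butyl)dimethylsilane; 3 ethyl but-2-ynoate
Product: 6 ethyl (2E,5R)-6-{[tert-butyl(dimethyl)silyl]oxy}-3,5-dimethylhex-2-enoate, via Grignard reagent 4 (not isolated), via alkenylcopper adduct 5 (not isolated)
Conditions: Mg, THF, 40 °C; CuI, −40 °C; 3, −78 °C; AcOH/MeOH, −78 °C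
Reagents that add atoms: none
Why: Syn-carbocupration of the ynoate and protonation with retention should give the (E)-enoate with the C11 methyl cis to the ester, as needed for the later γ-deprotonation; C9 comes unchanged from 1.

Step 3
Reactants: 6 ethyl (2E,5R)-6-{[tert-butyl(dimethyl)silyl]oxy}-3,5-dimethylhex-2-enoate
Product: 7 ethyl (2E,5R)-6-hydroxy-3,5-dimethylhex-2-enoate
Conditions: HF·pyridine, THF, 0 °C → rt
Reagents that add atoms: none
Why: Acidic fluoride desilylation frees the primary alcohol without the oxa-Michael closure that basic fluoride could trigger.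

Step 4
Reactants: 7 ethyl (2E,5R)-6-hydroxy-3,5-dimethylhex-2-enoate
Product: 8 ethyl (2E,5R)-3,5-dimethyl-6-oxohex-2-enoate
Conditions: Dess–Martin periodinane, CH2Cl2, 0 °C → rt; used at once
Reagents that add atoms: none
Why: Dess–Martin oxidation under non-basic conditions should give the α-branched aldehyde without epimerisation at C9.

Step 5
Reactants: 8 ethyl (2E,5R)-3,5-dimethyl-6-oxohex-2-enoate
Product: 9 ethyl (2E,5R,6E)-3,5,7-trimethyl-8-oxoocta-2,6-dienoate
Conditions: Ph3P=C(Me)CHO, toluene, 80 °C
Reagents that add atoms: 2-(triphenylphosphoranylidene)propanal, CC(C=O)=P(c1ccccc1)(c1ccccc1)c1ccccc1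
Why: Wittig olefination with the stabilised formyl ylide is E-selective and places the C2 methyl cis to C9, the geometry that later fixes the quaternary centre.

Step 6
Reactants: 9 ethyl (2E,5R,6E)-3,5,7-trimethyl-8-oxoocta-2,6-dienoate
Product: 10 ethyl (2E,5R,6E)-8,8-dimethoxy-3,5,7-trimethylocta-2,6-dienoate
Conditions: HC(OMe)3, PPTS (cat.), MeOH, rt
Reagents that add atoms: trimethyl orthoformate, COC(OC)OC
Why: Acetalisation removes the conjugation between the C8=C2 alkene and a carbonyl, so that the alkene can act as the nucleophilic partner of the ketene.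

Step 7
Reactants: 10 ethyl (2E,5R,6E)-8,8-dimethoxy-3,5,7-trimethylocta-2,6-dienoate
Product: 11 potassium (2E,5R,6E)-8,8-dimethoxy-3,5,7-trimethylocta-2,6-dienoate
Conditions: KOH (1.0 equiv), MeOH/H2O, 50 °C; evaporate and dry
Reagents that add atoms: potassium hydroxide, [K+].[OH-]
Why: Saponification to the potassium salt keeps the acetal intact and allows the acid chloride to be made without free HCl.

Step 8
Reactants: 11 potassium (2E,5R,6E)-8,8-dimethoxy-3,5,7-trimethylocta-2,6-dienoate
Product: 14 7-(dimethoxymethyl)-4,7-dimethyl-2-methylidenebicyclo[3.1.1]heptan-6-one, via acid chloride 12 (not isolated), via vinylketene 13 (not isolated)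
Conditions: (COCl)2, benzene, 0 °C → rt; evaporate; slow addition to Et3N, toluene, reflux (0.01 M)
Reagents that add atoms: none
Why: Oxalyl chloride gives acid chloride 12, and triethylamine removes HCl through the methyl group on C11 (cis to the carbonyl in the E acid) to give vinylketene 13, which adds to the C8=C2 alkene in a concerted, asynchronous intramolecular [2+2] cycloaddition. The closest known reaction type is the intramolecular vinylketene–alkene cycloaddition of (E)-3,7-dimethylocta-2,6-dienoyl chloride and its homologues, which gives 2-methylidenebicyclo[3.1.1]heptan-6-ones with a fully substituted C7 of that bicycle. Two rings close at once: the cyclobutanone (C1–C2–C8–C7) by the [2+2] itself and the six-membered ring (C1, C7–C11) through the three-atom tether. The bridged mode is expected over the fused one because the ketene carbonyl carbon C7 bonds to the less substituted C8 and the ketene α-carbon C1 to the fully substituted C2. C2 is set by suprafacial addition to the (E)-alkene (the methyl cis to C9 ends syn to the three-carbon bridge, the dimethoxymethyl group anti), and C1 and C8 are set relative to C9 by 1,3-allylic strain, with the C9–H eclipsing the alkene, the tether on one face and the C9 methyl on the other. The step needs high dilution against ketene dimerisation and the absence of protic acid for the acetal; the E geometry of the acid secures deprotonation at the methyl group.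

Step 9
Reactants: 14 7-(dimethoxymethyl)-4,7-dimethyl-2-methylidenebicyclo[3.1.1]heptan-6-one
Product: 15 [7-(dimethoxymethyl)-4,7-dimethyl-2-methylidenebicyclo[3.1.1]heptan-6-ylidene]acetonitrile (E/Z mixture)
Conditions: (EtO)2P(O)CH2CN, NaH, THF, 0 → 60 °C
Reagents that add atoms: diethyl (cyanomethyl)phosphonate, N#CCP(=O)(OCC)OCC
Why: Horner–Wadsworth–Emmons olefination of the strained, non-enolisable cyclobutanone installs C6 and C5 as a cyanomethylidene group; the alkene geometry is irrelevant.

Step 10
Reactants: 15 [7-(dimethoxymethyl)-4,7-dimethyl-2-methylidenebicyclo[3.1.1]heptan-6-ylidene]acetonitrile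
Product: 16 2-[7-(dimethoxymethyl)-4,7-dimethyl-2-methylidenebicyclo[3.1.1]heptan-6-yl]acetonitrile (side chain anti to the three-carbon bridge)
Conditions: Mg, MeOH, 0 °C → rt
Reagents that add atoms: none
Why: Dissolving-metal conjugate reduction of the unsaturated nitrile leaves the isolated alkene and the acetal untouched. C7 is expected to be set by product-development control at the pyramidal β-carbanion, whose carbon substituent takes the less congested exo position; only this epimer can close the seven-membered ring in step 13.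

Step 11
Reactants: 16 2-[7-(dimethoxymethyl)-4,7-dimethyl-2-methylidenebicyclo[3.1.1]heptan-6-yl]acetonitrile
Product: 18 2-[7-(dimethoxymethyl)-4,7-dimethyl-2-methylidenebicyclo[3.1.1]heptan-6-yl]-2-methylpropanenitrile, via monomethyl nitrile 17 (not isolated)
Conditions: LDA, THF, −78 °C; MeI, −78 → 0 °C; then LDA, −78 °C; MeI, DMPU, −78 °C → rt
Reagents that add atoms: iodomethane, CI
Why: Two successive α-alkylations of the nitrile anion build the quaternary C6; the small nitrile tolerates the second, hindered alkylation.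

Step 12
Reactants: 18 2-[7-(dimethoxymethyl)-4,7-dimethyl-2-methylidenebicyclo[3.1.1]heptan-6-yl]-2-methylpropanenitrile
Product: 20 4,7-dimethyl-6-(2-methyl-3-oxobutan-2-yl)-2-methylidenebicyclo[3.1.1]heptane-7-carbaldehyde, via lithium ketimide 19 (not isolated)
Conditions: MeLi, Et2O, 0 °C → rt; then AcOH/H2O/THF (3:1:1), rt
Reagents that add atoms: methyllithium, [Li]C; water, O
Why: Addition of methyllithium to the tertiary nitrile gives the ketimide, and mild aqueous acetic acid hydrolyses it and the dimethyl acetal without protonating the acid-sensitive exocyclic alkene.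

Step 13
Reactants: 20 4,7-dimethyl-6-(2-methyl-3-oxobutan-2-yl)-2-methylidenebicyclo[3.1.1]heptane-7-carbaldehyde
Product: 21 2,6,6,9-tetramethyl-11-methylidenetricyclo[5.4.0.0(2,8)]undec-3-en-5-one
Conditions: KOH, MeOH, rt → 45 °C
Reagents that add atoms: none
Why: The intramolecular aldol condensation (7-enolendo-exo-trig) is unambiguous because the aldehyde on quaternary C2 cannot enolise and the ketone on quaternary C6 can enolise only at its methyl group; the 1,3-syn placement on the cyclobutane holds the two groups together.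

Step 14
Reactants: 21 2,6,6,9-tetramethyl-11-methylidenetricyclo[5.4.0.0(2,8)]undec-3-en-5-one
Product: 23 (3R)-3-hydroxy-2,6,6,9-tetramethyl-11-methylidenetricyclo[5.4.0.0(2,8)]undecan-5-one, via boronate 22 (not isolated)
Conditions: CuCl (cat.), NaOtBu (cat.), (R,S)-Josiphos (cat.), B2pin2, MeOH, THF, rt; then NaBO3·4H2O, THF/H2O, rt
Reagents that add atoms: sodium perborate, [Na+].[Na+].O[B-]1(O)OO[B-](O)(O)OO1
Why: Copper-catalysed enantioselective conjugate borylation and oxidation with retention set C3. The two enone faces differ only through remote groups, so the chiral ligand should control the sense; the ligand enantiomer is chosen to give (3R).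

Step 15
Reactants: 23 (3R)-3-hydroxy-2,6,6,9-tetramethyl-11-methylidenetricyclo[5.4.0.0(2,8)]undecan-5-one
Product: 24 (3R,5R)-2,6,6,9-tetramethyl-11-methylidenetricyclo[5.4.0.0(2,8)]undecane-3,5-diol
Conditions: Me4NBH(OAc)3, AcOH/MeCN (1:1), −20 °C
Reagents that add atoms: none
Why: Evans–Saksena hydroxyl-directed reduction delivers hydride intramolecularly from the C3 alkoxyborohydride and should give the 1,3-anti (trans) diol, which fixes C5 as (R).

Step 16
Reactants: 24 (3R,5R)-2,6,6,9-tetramethyl-11-methylidenetricyclo[5.4.0.0(2,8)]undecane-3,5-diol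
Product: 26 (1R,2R,3R,5R,7S,8S,9R)-3,5-dihydroxy-2,6,6,9-tetramethyltricyclo[5.4.0.0(2,8)]undecan-11-one, via ozonide 25 (not isolated)
Conditions: O3, CH2Cl2, −78 °C; then Me2S, −78 °C → rt
Reagents that add atoms: ozone, [O-][O+]=O
Why: Ozonolysis of the only remaining alkene with reductive work-up unveils the C11 ketone; no stereocentre is touched, since C1 is a bridgehead and cannot epimerise.

Step 17
Reactants: 26 (1R,2R,3R,5R,7S,8S,9R)-3,5-dihydroxy-2,6,6,9-tetramethyltricyclo[5.4.0.0(2,8)]undecan-11-one
Product: 27 (1R,2R,3R,5R,7S,8S,9R)-2,6,6,9-tetramethyl-11-oxotricyclo[5.4.0.0(2,8)]undecane-3,5-diyl bis[(2Z)-2-methylbut-2-enoate]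
Conditions: angelic acid, 2,4,6-trichlorobenzoyl chloride, Et3N, toluene, rt; then 26, 80 °C
Reagents that add atoms: (Z)-2-methylbut-2-enoic acid (angelic acid), C/C=C(/C)C(=O)O
Why: Yamaguchi-type acylation through the mixed 2,4,6-trichlorobenzoic anhydride esterifies hindered secondary alcohols with angelic acid with little Z-to-E isomerisation.

**Compound list**

1 | (S)-3-bromo-2-methylpropan-1-ol | BrC[C@H](CO)C | starting material
2 | (S)-(3-bromo-2-methylpropoxy)(tert-butyl)dimethylsilane | BrC[C@H](CO[Si](C)(C)C(C)(C)C)C | intermediate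
3 | ethyl but-2-ynoate | CCOC(=O)C#CC | starting material
4 | Grignard reagent of 2, bromo[(S)-3-{[tert-butyl(dimethyl)silyl]oxy}-2-methylpropyl]magnesium | Br[Mg]C[C@H](CO[Si](C)(C)C(C)(C)C)C | intermediate
5 | alkenylcopper adduct, ethyl (5R)-6-{[tert-butyl(dimethyl)silyl]oxy}-2-cuprio-3,5-dimethylhex-2-enoate (copper cis to C4) | CCOC(=O)/C([Cu])=C(\C)C[C@H](CO[Si](C)(C)C(C)(C)C)C | intermediate
6 | ethyl (2E,5R)-6-{[tert-butyl(dimethyl)silyl]oxy}-3,5-dimethylhex-2-enoate | CCOC(=O)/C=C(\C)C[C@H](CO[Si](C)(C)C(C)(C)C)C | intermediate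
7 | ethyl (2E,5R)-6-hydroxy-3,5-dimethylhex-2-enoate | CCOC(=O)/C=C(\C)C[C@H](CO)C | intermediate
8 | ethyl (2E,5R)-3,5-dimethyl-6-oxohex-2-enoate | CCOC(=O)/C=C(\C)C[C@H](C=O)C | intermediate
9 | ethyl (2E,5R,6E)-3,5,7-trimethyl-8-oxoocta-2,6-dienoate | CCOC(=O)/C=C(\C)C[C@H](/C=C(\C)C=O)C | intermediate
10 | ethyl (2E,5R,6E)-8,8-dimethoxy-3,5,7-trimethylocta-2,6-dienoate | CCOC(=O)/C=C(\C)C[C@H](/C=C(\C)C(OC)OC)C | intermediate
11 | potassium (2E,5R,6E)-8,8-dimethoxy-3,5,7-trimethylocta-2,6-dienoate | [K+].[O-]C(=O)/C=C(\C)C[C@H](/C=C(\C)C(OC)OC)C | intermediate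
12 | (2E,5R,6E)-8,8-dimethoxy-3,5,7-trimethylocta-2,6-dienoyl chloride | ClC(=O)/C=C(\C)C[C@H](/C=C(\C)C(OC)OC)C | intermediate
13 | vinylketene, (5R,6E)-8,8-dimethoxy-5,7-dimethyl-3-methylideneocta-1,6-dien-1-one | O=C=CC(=C)C[C@H](/C=C(\C)C(OC)OC)C | intermediate
14 | 7-(dimethoxymethyl)-4,7-dimethyl-2-methylidenebicyclo[3.1.1]heptan-6-one (7-methyl syn to the three-carbon bridge; 4-methyl on the side of C6; ring stereocentres as in 27) | COC(OC)[C@]2(C)[C@@H]3C(=O)[C@H]2C(=C)C[C@H]3C | intermediate
15 | [7-(dimethoxymethyl)-4,7-dimethyl-2-methylidenebicyclo[3.1.1]heptan-6-ylidene]acetonitrile (E/Z mixture) | COC(OC)[C@]2(C)[C@@H]3C(=CC#N)[C@H]2C(=C)C[C@H]3C | intermediate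
16 | 2-[7-(dimethoxymethyl)-4,7-dimethyl-2-methylidenebicyclo[3.1.1]heptan-6-yl]acetonitrile (side chain anti to the three-carbon bridge) | COC(OC)[C@]2(C)[C@@H]3[C@@H]([C@H]2C(=C)C[C@H]3C)CC#N | intermediate
17 | 2-[7-(dimethoxymethyl)-4,7-dimethyl-2-methylidenebicyclo[3.1.1]heptan-6-yl]propanenitrile (epimers at the nitrile α-carbon) | COC(OC)[C@]2(C)[C@@H]3[C@@H]([C@H]2C(=C)C[C@H]3C)C(C)C#N | intermediate
18 | 2-[7-(dimethoxymethyl)-4,7-dimethyl-2-methylidenebicyclo[3.1.1]heptan-6-yl]-2-methylpropanenitrile | COC(OC)[C@]2(C)[C@@H]3[C@@H]([C@H]2C(=C)C[C@H]3C)C(C)(C)C#N | intermediate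
19 | lithium ketimide from 18 and methyllithium | COC(OC)[C@]2(C)[C@@H]3[C@@H]([C@H]2C(=C)C[C@H]3C)C(C)(C)C(C)=N[Li] | intermediate
20 | 4,7-dimethyl-6-(2-methyl-3-oxobutan-2-yl)-2-methylidenebicyclo[3.1.1]heptane-7-carbaldehyde | O=C[C@]2(C)[C@@H]3[C@@H]([C@H]2C(=C)C[C@H]3C)C(C)(C)C(C)=O | intermediate
21 | 2,6,6,9-tetramethyl-11-methylidenetricyclo[5.4.0.0(2,8)]undec-3-en-5-one (ring stereocentres as in 27) | O=C1C=C[C@]2(C)[C@@H]3[C@@H]([C@H]2C(=C)C[C@H]3C)C1(C)C | intermediate
22 | 3-(pinacolboryl) ketone, 2,6,6,9-tetramethyl-11-methylidene-3-(4,4,5,5-tetramethyl-1,3,2-dioxaborolan-2-yl)tricyclo[5.4.0.0(2,8)]undecan-5-one | O=C1C[C@@H](B4OC(C)(C)C(C)(C)O4)[C@]2(C)[C@@H]3[C@@H]([C@H]2C(=C)C[C@H]3C)C1(C)C | intermediate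
23 | (3R)-3-hydroxy-2,6,6,9-tetramethyl-11-methylidenetricyclo[5.4.0.0(2,8)]undecan-5-one | O=C1C[C@@H](O)[C@]2(C)[C@@H]3[C@@H]([C@H]2C(=C)C[C@H]3C)C1(C)C | intermediate
24 | (3R,5R)-2,6,6,9-tetramethyl-11-methylidenetricyclo[5.4.0.0(2,8)]undecane-3,5-diol | O[C@@H]1C[C@@H](O)[C@]2(C)[C@@H]3[C@@H]([C@H]2C(=C)C[C@H]3C)C1(C)C | intermediate
25 | ozonide of 24 (spiro-1,2,4-trioxolane at C11) | O[C@@H]1C[C@@H](O)[C@]2(C)[C@@H]3[C@@H]([C@H]2C4(OCOO4)C[C@H]3C)C1(C)C | intermediate
26 | (1R,2R,3R,5R,7S,8S,9R)-3,5-dihydroxy-2,6,6,9-tetramethyltricyclo[5.4.0.0(2,8)]undecan-11-one | O[C@@H]1C[C@@H](O)[C@]2(C)[C@@H]3[C@@H]([C@H]2C(=O)C[C@H]3C)C1(C)C | intermediate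
27 | (1R,2R,3R,5R,7S,8S,9R)-2,6,6,9-tetramethyl-11-oxotricyclo[5.4.0.0(2,8)]undecane-3,5-diyl bis[(2Z)-2-methylbut-2-enoate] | C/C=C(/C)C(=O)O[C@@H]1C[C@@H](OC(=O)/C(C)=C\C)[C@]2(C)[C@@H]3[C@@H]([C@H]2C(=O)C[C@H]3C)C1(C)C | target

Total step count: 17. Longest linear sequence: 17 steps (the route is fully linear from 1).

**Steps most likely to fail**

Step 10. Protonation of C7 could occur from the open exo face, which would put the cyanomethyl group on the side of the three-carbon bridge; that epimer cannot cyclise in step 13 and is lost. The fallback sets out from 14 and returns at 21, and reverses the order in which carbon and hydrogen arrive at C7. 2-Lithio-2-methylpropanenitrile (isobutyronitrile, LDA, THF, −78 °C) should add to the C7 ketone from the same open face and give the hydroxy nitrile F1 with the carbon chain already exo. Excess methyllithium followed by the acetic acid work-up of step 12 would give the hydroxy keto aldehyde F2. Aldol condensation under amine catalysis (pyrrolidine, AcOH, to avoid retro-aldol cleavage) would give the tricyclic hydroxy enone F3. The tertiary hydroxyl would be converted into the methyl oxalate F4 (methyl chlorooxoacetate, DMAP) and removed with Bu3SnH/AIBN in refluxing toluene. Since C7 is then a ring-fusion carbon of the closed cage, the radical can take up hydrogen only on the former hydroxyl side, which gives 21.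

Step 8. Ketene dimerisation or oligomerisation could outrun the cycloaddition, because the acetal lowers the nucleophilicity of the alkene. The fallback sets out from 11 and returns at 14, and uses a keteniminium ion instead of the ketene. Acid chloride 12, made as before, is treated with triethylamine and then dimethylamine at 0 °C, so that vinylketene 13 is trapped as the deconjugated N,N-dimethylamide F5. Tf2O and 2,4,6-collidine in 1,2-dichloroethane at 80 °C generate the much more electrophilic keteniminium ion. Its intramolecular [2+2] cycloaddition, under the same regio- and stereocontrol, gives the cyclobutaniminium triflate F6, which aqueous NaHCO3 hydrolyses to 14.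

Step 17. Acylation of the two neopentyl-type hydroxyls could stay incomplete, and the forcing conditions could isomerise the angeloyl group to the (E)-isomer. The fallback sets out from 26 and returns at 27, and builds the Z alkenes after the ester bonds are made. Diol 26 is acylated with 2-[bis(2,2,2-trifluoroethoxy)phosphoryl]propanoic acid (DCC, DMAP, heat if required, as no alkene geometry is at risk) to give the bis(phosphonate) F7. Still–Gennari olefination (KHMDS 2.0 equiv, 18-crown-6, THF, −78 °C; acetaldehyde) then forms both (Z)-2-methylbut-2-enoates.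

**Further compounds**

F1 | step 10 | 2-[7-(dimethoxymethyl)-6-hydroxy-4,7-dimethyl-2-methylidenebicyclo[3.1.1]heptan-6-yl]-2-methylpropanenitrile (hydroxyl syn to the three-carbon bridge) | COC(OC)[C@]2(C)[C@@H]3[C@@](O)([C@H]2C(=C)C[C@H]3C)C(C)(C)C#N
F2 | step 10 | 6-hydroxy-4,7-dimethyl-6-(2-methyl-3-oxobutan-2-yl)-2-methylidenebicyclo[3.1.1]heptane-7-carbaldehyde | O=C[C@]2(C)[C@@H]3[C@@](O)([C@H]2C(=C)C[C@H]3C)C(C)(C)C(C)=O
F3 | step 10 | 7-hydroxy-2,6,6,9-tetramethyl-11-methylidenetricyclo[5.4.0.0(2,8)]undec-3-en-5-one | O=C1C=C[C@]2(C)[C@@H]3[C@@](O)([C@H]2C(=C)C[C@H]3C)C1(C)C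
F4 | step 10 | methyl 2,6,6,9-tetramethyl-11-methylidene-5-oxotricyclo[5.4.0.0(2,8)]undec-3-en-7-yl oxalate | O=C1C=C[C@]2(C)[C@@H]3[C@@](OC(=O)C(=O)OC)([C@H]2C(=C)C[C@H]3C)C1(C)C
F5 | step 8 | (5R,6E)-8,8-dimethoxy-N,N,5,7-tetramethyl-3-methylideneoct-6-enamide | CN(C)C(=O)CC(=C)C[C@H](/C=C(\C)C(OC)OC)C
F6 | step 8 | N-[7-(dimethoxymethyl)-4,7-dimethyl-2-methylidenebicyclo[3.1.1]heptan-6-ylidene]-N-methylmethanaminium trifluoromethanesulfonate | COC(OC)[C@]2(C)[C@@H]3C(=[N+](C)C)[C@H]2C(=C)C[C@H]3C.[O-]S(=O)(=O)C(F)(F)F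
F7 | step 17 | 2,6,6,9-tetramethyl-11-oxotricyclo[5.4.0.0(2,8)]undecane-3,5-diyl bis{2-[bis(2,2,2-trifluoroethoxy)phosphoryl]propanoate} | CC(C(=O)O[C@@H]1C[C@@H](OC(=O)C(C)P(=O)(OCC(F)(F)F)OCC(F)(F)F)[C@]2(C)[C@@H]3[C@@H]([C@H]2C(=O)C[C@H]3C)C1(C)C)P(=O)(OCC(F)(F)F)OCC(F)(F)F
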